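**Plan**
1. Units are numbered 1 (top epigallocatechin) to 4 (bottom epicatechin); unit 3 carries the gallate. Retrosynthetic cuts, in order: benzyl ethers, the C3–O bond of unit 1 (from C3–B) and the gallate ester; then O1–C2 and C3–C4 of ring C of unit 1 together (retro-hetero-Diels–Alder); then the C4(unit 1)–C8(unit 2) bond; then the two lower C4–C8 interflavan bonds.
2. Enabling feature: in unit 1 the array O1–C8a=C4a–C4 is a 2-hydroxybenzyl unit of phloroglucinol ring A whose C4 is doubly benzylic (ring A of unit 1 and C8 of ring A of unit 2), i.e. a latent o-quinone methide heterodiene. C2–C3 is a cis-aryl/oxygen two-carbon unit, i.e. a (Z)-styrene dienophile with boron as masked 3-OH.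
3. Forward: benzylated (−)-epicatechin is extended upward by two TMSOTf couplings with C4-activated (−)-epigallocatechin units (the second capped with bromine at C8) to a trimer. Br→Li and addition to a salicylaldehyde bring in C4 and ring A of unit 1, and the [4+2] addition of a (Z)-alkenylboronate closes ring C. Acylation, C–B oxidation and hydrogenolysis finish.
4. Stereochemistry: C2/C3 of units 2–4 come from the natural flavan-3-ols; both lower C4 centres arise by attack anti to the axial C3 substituent (4β). In unit 1, C2/C3 cis comes from the Z-alkene, C3/C4 trans from the exo approach, the absolute sense from a chiral phosphoric acid, and C–B→C–O goes with retention.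
5. The boronate also keeps the 3-oxygen of unit 1 masked, so that only the 3-OH of unit 3 is acylated.

Key step: step 13

Remark on the chemistry: the facial sense of the chiral phosphoric acid in step 13 is assumed from the usual shielding model of a hydrogen-bonded methide; the (R)-acid is written and the (S)-acid would be used if the sense proved opposite.

**Route**

Step 1
Reactants: 1 (−)-epicatechin
Product: 3 penta-O-benzylepicatechin, via tetra-O-benzylepicatechin 2 (not isolated)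
Conditions: BnBr, K2CO3, DMF, 0 °C → rt; then NaH, BnBr, 0 °C → rt
Reagents that add atoms: benzyl bromide, BrCc1ccccc1
Why: Williamson ether synthesis, the four phenols being alkylated with carbonate before NaH is added for the secondary 3-OH, so that no free phenoxide meets strong base and the C2 and C3 centres of the natural product are kept.

Step 2
Reactants: 4 (−)-epigallocatechin
Product: 5 5,7,3′,4′,5′-penta-O-benzylepigallocatechin (3-OH free)
Conditions: BnBr, K2CO3, DMF, 0 °C → rt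
Reagents that add atoms: benzyl bromide, BrCc1ccccc1
Why: Williamson ether synthesis under carbonate conditions alkylates only the five phenols and leaves the 3-OH and the (2R,3R) centres untouched.

Step 3
Reactants: 5 penta-O-benzylepigallocatechin
Product: 6 4β-(2-ethoxyethoxy)-5,7,3′,4′,5′-penta-O-benzylepigallocatechin
Conditions: DDQ, 2-ethoxyethanol, CH2Cl2, rt
Reagents that add atoms: 2-ethoxyethanol, CCOCCO
Why: DDQ benzylic oxidation (hydride abstraction at C4, assisted by ring A) gives the C4 cation, which the alcohol captures anti to the axial 3-OH to give the 4β ether, a centre that is ionised again in the couplings.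

Step 4
Reactants: 6 4β-(2-ethoxyethoxy) electrophile; 3 penta-O-benzylepicatechin (excess)
Product: 7 penta-O-benzylepigallocatechin-(4β→8)-penta-O-benzylepicatechin (3-OH of the upper unit free)
Conditions: TMSOTf (0.5 equiv), CH2Cl2, −78 °C
Reagents that add atoms: none
Why: Lewis-acid-promoted Friedel–Crafts interflavan coupling in which the C4 cation from 6 is attacked by C8 of 3 anti to the axial 3-OH, which sets the new C4 centre 3,4-trans (4β), while the excess of 3 keeps 6 from condensing with itself.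

Step 5
Reactants: 6 4β-(2-ethoxyethoxy)-penta-O-benzylepigallocatechin
Product: 8 8-bromo-4β-(2-ethoxyethoxy)-5,7,3′,4′,5′-penta-O-benzylepigallocatechin
Conditions: NBS (1.05 equiv), CH2Cl2, −20 °C
Reagents that add atoms: N-bromosuccinimide, O=C1CCC(=O)N1Br
Why: electrophilic aromatic bromination goes to C8, the most nucleophilic position of phloroglucinol ring A, and gives a cap that blocks self-condensation and later serves as the handle for lithiation.

Step 6
Reactants: 8 8-bromo-4β-(2-ethoxyethoxy)-penta-O-benzylepigallocatechin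
Product: 9 8-bromo-4β-(2-ethoxyethoxy)-3,5,7,3′,4′,5′-hexa-O-benzylepigallocatechin
Conditions: NaH, BnBr, Bu4NI (cat.), THF/DMF, 0 °C → rt
Reagents that add atoms: benzyl bromide, BrCc1ccccc1
Why: Williamson ether synthesis of the secondary alkoxide, to which the C4 ether and the aryl bromide are inert, masks the 3-OH that would otherwise compete in the later acylation and in the trapping of the methide.

Step 7
Reactants: 9 bromine-capped electrophile; 7 dimer
Product: 10 trimer bromide: 8-bromo-hexa-O-benzylepigallocatechin-(4β→8)-penta-O-benzylepigallocatechin(3-OH free)-(4β→8)-penta-O-benzylepicatechin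
Conditions: TMSOTf (0.5 equiv), CH2Cl2, −78 → −40 °C
Reagents that add atoms: none
Why: second Friedel–Crafts interflavan coupling, in which the capped electrophile 9 cannot self-condense and the only free C8 of 7 attacks the C4 cation anti to the axial 3-benzyloxy group to set the 4β centre.

Step 8
Reactants: 11 2,4,6-trihydroxybenzaldehyde
Product: 12 4,6-bis(benzyloxy)-2-hydroxybenzaldehyde
Conditions: BnBr (2.1 equiv), K2CO3 (2.2 equiv), DMF, rt
Reagents that add atoms: benzyl bromide, BrCc1ccccc1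
Why: Williamson ether synthesis with two equivalents of benzyl bromide alkylates the 4-OH and one ortho OH, the remaining ortho OH being deactivated by its hydrogen bond to the aldehyde.

Step 9
Reactants: 12 4,6-bis(benzyloxy)-2-hydroxybenzaldehyde
Product: 13 4,6-bis(benzyloxy)-2-(triethylsilyloxy)benzaldehyde
Conditions: Et3SiCl, imidazole, DMF, 0 °C → rt
Reagents that add atoms: chlorotriethylsilane, CC[Si](Cl)(CC)CC
Why: silyl ether formation at the phenol removes the acidic proton and restores the electrophilicity of the aldehyde for the organolithium addition.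

Step 10
Reactants: 10 trimer bromide; 13 silylated aldehyde
Product: 16 trimer benzhydrol (carbinol epimers), via dilithiated trimer 14 (not isolated), via silyl-protected adduct 15 (not isolated)
Conditions: t-BuLi (3.1 equiv), THF, −78 °C; 13 (2 equiv), −78 → −30 °C; then AcOH, Bu4NF, THF, 0 °C
Reagents that add atoms: none
Why: bromine–lithium exchange followed by 1,2-addition of the aryllithium to the aldehyde and fluoride desilylation; the carbinol centre arises as a mixture of epimers, which is of no consequence because it becomes trigonal in step 13.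

Step 11
Reactants: 17 3,4,5-tris(benzyloxy)benzaldehyde
Product: 18 1,2,3-tris(benzyloxy)-5-ethynylbenzene
Conditions: dimethyl (1-diazo-2-oxopropyl)phosphonate, K2CO3, MeOH/THF, rt
Reagents that add atoms: dimethyl (1-diazo-2-oxopropyl)phosphonate, COP(=O)(OC)C(=[N+]=[N-])C(C)=O
Why: Seyferth–Gilbert homologation with the Ohira–Bestmann reagent converts the aromatic aldehyde into the terminal alkyne under mild carbonate conditions.

Step 12
Reactants: 18 aryl alkyne
Product: 19 (Z)-2-[2-(3,4,5-tris(benzyloxy)phenyl)ethenyl]-4,4,5,5-tetramethyl-1,3,2-dioxaborolane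
Conditions: pinacolborane, [RhCl(C8H12)]2 (1.5 mol %, C8H12 = 1,5-cyclooctadiene), P(i-Pr)3, Et3N, cyclohexane, rt
Reagents that add atoms: pinacolborane, CC1(C)OBOC1(C)C
Why: rhodium-catalysed trans-hydroboration of the terminal alkyne through a rhodium vinylidene places boron at the terminal carbon and cis to the aryl group, which gives the (Z)-alkenylboronate.

Step 13
Reactants: 16 trimer benzhydrol; 19 (Z)-alkenylboronate (3 equiv)
Product: 21 boryl tetramer (cycloadduct), via o-quinone methide 20 (not isolated)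
Conditions: (R)-3,3′-bis(2,4,6-triisopropylphenyl)-1,1′-binaphthyl-2,2′-diyl hydrogen phosphate (20 mol %), 5 Å molecular sieves, toluene (0.01 M), 0 °C → rt
Reagents that add atoms: none
Why: Proposed new method: the chiral phosphoric acid ionises the doubly benzylic carbinol of 16, with loss of water to the sieves, to the hydrogen-bonded (E)-o-quinone methide 20 (O1=C8a–C4a=C4 of unit 1), which reacts as a heterodiene with the (Z)-alkenylboronate 19 in an asynchronous inverse-electron-demand hetero-Diels–Alder reaction, the boron-bearing carbon (C3) bonding to C4 and the phenolic oxygen closing on the benzylic carbon (C2); the closest known reaction type is the Brønsted-acid-catalysed [4+2] cycloaddition of o-quinone methides made in situ from 2-hydroxybenzhydrols with styrenes and β-substituted styrenes, which has not been shown with an alkenylboronate or on an oligomeric substrate. Ring C of unit 1 is closed as the six-membered ring of the [4+2] addition (in the stepwise limit a 6-endo capture of the C2 benzylic cation by O1). C2 and C3 are set cis by suprafacial addition across the (Z)-alkene, C4 is set trans to C3 by the exo approach to the (E)-methide, because the endo quadrant under ring A is blocked by the 5-benzyloxy group and by the ortho substituents of the twisted ring A of unit 2, and the absolute sense (which face of the methide is attacked) is set by the chiral phosphate bound at O1, the stereocentres of units 2 to 4 being too remote to decide it. The regioselectivity needed (C3 to C4, not C2 to C4) is secured by the 3,4,5-tris(benzyloxy)phenyl group and the C–B bond, which both stabilise positive charge at C2. The chemoselectivity needed is secured because only the bis(trioxyaryl)carbinol ionises under a weak acid, while the interflavan bonds, the benzyl ethers, the free 3-OH of unit 3 and the boronate are inert, and high dilution with excess 19 suppresses self-trapping of 20.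

Step 14
Reactants: 21 boryl tetramer; 22 3,4,5-tris(benzyloxy)benzoic acid
Product: 23 boryl tetramer gallate (ester at O3 of unit 3)
Conditions: DCC, DMAP, CH2Cl2, rt
Reagents that add atoms: none
Why: Steglich esterification acylates the 3-OH of unit 3, the only free hydroxyl group, because the 3-oxygen of unit 1 is still masked as the boronate.

Step 15
Reactants: 23 boryl tetramer gallate
Product: 24 tetracosa-O-benzyl tetramer gallate (3-OH of unit 1 free)
Conditions: NaBO3·4H2O, THF/H2O, rt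
Reagents that add atoms: sodium perborate, [Na+].[Na+].O[B-]1(O)OO[B-](O)(O)OO1
Why: oxidation of the secondary alkylboronate with perborate (1,2-shift of carbon from boron to oxygen) goes with retention and so delivers the 3-OH of unit 1 cis to the C2 aryl group, under conditions mild enough for the gallate ester.

Step 16
Reactants: 24 tetracosa-O-benzyl tetramer gallate
Product: 25 target
Conditions: H2 (1 atm), Pd(OH)2 on carbon, THF/MeOH/H2O, rt
Reagents that add atoms: none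
Why: catalytic hydrogenolysis cleaves all twenty-four benzyl ethers without touching the interflavan bonds, the ester or any stereocentre.

**Compound list**

1 | (−)-epicatechin, (2R,3R)-2-(3,4-dihydroxyphenyl)chromane-3,5,7-triol | O[C@@H]1Cc2c(O)cc(O)cc2O[C@@H]1c1ccc(O)c(O)c1 | starting material
2 | 5,7,3′,4′-tetra-O-benzyl-(−)-epicatechin | O[C@@H]1Cc2c(OCc9ccccc9)cc(OCc9ccccc9)cc2O[C@@H]1c8ccc(OCc9ccccc9)c(OCc9ccccc9)c8 | intermediate
3 | 3,5,7,3′,4′-penta-O-benzyl-(−)-epicatechin | c9ccccc9CO[C@@H]1Cc2c(OCc9ccccc9)cc(OCc9ccccc9)cc2O[C@@H]1c8ccc(OCc9ccccc9)c(OCc9ccccc9)c8 | intermediate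
4 | (−)-epigallocatechin, (2R,3R)-2-(3,4,5-trihydroxyphenyl)chromane-3,5,7-triol | O[C@@H]1Cc2c(O)cc(O)cc2O[C@@H]1c1cc(O)c(O)c(O)c1 | starting material
5 | 5,7,3′,4′,5′-penta-O-benzyl-(−)-epigallocatechin | O[C@@H]1Cc2c(OCc9ccccc9)cc(OCc9ccccc9)cc2O[C@@H]1c8cc(OCc9ccccc9)c(OCc9ccccc9)c(OCc9ccccc9)c8 | intermediate
6 | 4β-(2-ethoxyethoxy)-5,7,3′,4′,5′-penta-O-benzylepigallocatechin (2,3-cis, 3,4-trans) | CCOCCO[C@H]1c2c(OCc9ccccc9)cc(OCc9ccccc9)cc2O[C@H](c8cc(OCc9ccccc9)c(OCc9ccccc9)c(OCc9ccccc9)c8)[C@@H]1O | intermediate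
7 | dimer: 5,7,3′,4′,5′-penta-O-benzylepigallocatechin-(4β→8)-3,5,7,3′,4′-penta-O-benzylepicatechin, 3-OH of the upper unit free | O[C@@H]1[C@@H](c3c(OCc9ccccc9)cc(OCc9ccccc9)c4c3O[C@H](c8ccc(OCc9ccccc9)c(OCc9ccccc9)c8)[C@H](OCc9ccccc9)C4)c2c(OCc9ccccc9)cc(OCc9ccccc9)cc2O[C@@H]1c8cc(OCc9ccccc9)c(OCc9ccccc9)c(OCc9ccccc9)c8 | intermediate
8 | 8-bromo-4β-(2-ethoxyethoxy)-5,7,3′,4′,5′-penta-O-benzylepigallocatechin | CCOCCO[C@H]1c2c(OCc9ccccc9)cc(OCc9ccccc9)c(Br)c2O[C@H](c8cc(OCc9ccccc9)c(OCc9ccccc9)c(OCc9ccccc9)c8)[C@@H]1O | intermediate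
9 | 8-bromo-4β-(2-ethoxyethoxy)-3,5,7,3′,4′,5′-hexa-O-benzylepigallocatechin | CCOCCO[C@H]1c2c(OCc9ccccc9)cc(OCc9ccccc9)c(Br)c2O[C@H](c8cc(OCc9ccccc9)c(OCc9ccccc9)c(OCc9ccccc9)c8)[C@@H]1OCc9ccccc9 | intermediate
10 | trimer bromide: 8-bromo-hexa-O-benzylepigallocatechin-(4β→8)-penta-O-benzylepigallocatechin (3-OH free)-(4β→8)-penta-O-benzylepicatechin | O[C@@H]1[C@@H](c3c(OCc9ccccc9)cc(OCc9ccccc9)c4c3O[C@H](c8ccc(OCc9ccccc9)c(OCc9ccccc9)c8)[C@H](OCc9ccccc9)C4)c2c(OCc9ccccc9)cc(OCc9ccccc9)c([C@H]3c4c(OCc9ccccc9)cc(OCc9ccccc9)c(Br)c4O[C@H](c8cc(OCc9ccccc9)c(OCc9ccccc9)c(OCc9ccccc9)c8)[C@@H]3OCc9ccccc9)c2O[C@@H]1c8cc(OCc9ccccc9)c(OCc9ccccc9)c(OCc9ccccc9)c8 | intermediate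
11 | 2,4,6-trihydroxybenzaldehyde | O=Cc1c(O)cc(O)cc1O | starting material
12 | 4,6-bis(benzyloxy)-2-hydroxybenzaldehyde | O=Cc1c(O)cc(OCc9ccccc9)cc1OCc9ccccc9 | intermediate
13 | 4,6-bis(benzyloxy)-2-(triethylsilyloxy)benzaldehyde | O=Cc1c(O[Si](CC)(CC)CC)cc(OCc9ccccc9)cc1OCc9ccccc9 | intermediate
14 | dilithiated trimer: C8-lithio compound of 10 with the lithium 3-alkoxide of unit 3 | [Li]O[C@@H]1[C@@H](c3c(OCc9ccccc9)cc(OCc9ccccc9)c4c3O[C@H](c8ccc(OCc9ccccc9)c(OCc9ccccc9)c8)[C@H](OCc9ccccc9)C4)c2c(OCc9ccccc9)cc(OCc9ccccc9)c([C@H]3c4c(OCc9ccccc9)cc(OCc9ccccc9)c([Li])c4O[C@H](c8cc(OCc9ccccc9)c(OCc9ccccc9)c(OCc9ccccc9)c8)[C@@H]3OCc9ccccc9)c2O[C@@H]1c8cc(OCc9ccccc9)c(OCc9ccccc9)c(OCc9ccccc9)c8 | intermediate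
15 | silyl-protected adduct: trimer whose C8 (unit 2) carries CH(OH)[4,6-bis(benzyloxy)-2-(triethylsilyloxy)phenyl], drawn in the neutral form, carbinol epimers | O[C@@H]1[C@@H](c3c(OCc9ccccc9)cc(OCc9ccccc9)c4c3O[C@H](c8ccc(OCc9ccccc9)c(OCc9ccccc9)c8)[C@H](OCc9ccccc9)C4)c2c(OCc9ccccc9)cc(OCc9ccccc9)c([C@H]3c4c(OCc9ccccc9)cc(OCc9ccccc9)c(C(O)c5c(O[Si](CC)(CC)CC)cc(OCc9ccccc9)cc5OCc9ccccc9)c4O[C@H](c8cc(OCc9ccccc9)c(OCc9ccccc9)c(OCc9ccccc9)c8)[C@@H]3OCc9ccccc9)c2O[C@@H]1c8cc(OCc9ccccc9)c(OCc9ccccc9)c(OCc9ccccc9)c8 | intermediate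
16 | trimer benzhydrol: trimer whose C8 (unit 2) carries CH(OH)[4,6-bis(benzyloxy)-2-hydroxyphenyl], carbinol epimers | O[C@@H]1[C@@H](c3c(OCc9ccccc9)cc(OCc9ccccc9)c4c3O[C@H](c8ccc(OCc9ccccc9)c(OCc9ccccc9)c8)[C@H](OCc9ccccc9)C4)c2c(OCc9ccccc9)cc(OCc9ccccc9)c([C@H]3c4c(OCc9ccccc9)cc(OCc9ccccc9)c(C(O)c5c(O)cc(OCc9ccccc9)cc5OCc9ccccc9)c4O[C@H](c8cc(OCc9ccccc9)c(OCc9ccccc9)c(OCc9ccccc9)c8)[C@@H]3OCc9ccccc9)c2O[C@@H]1c8cc(OCc9ccccc9)c(OCc9ccccc9)c(OCc9ccccc9)c8 | intermediate
17 | 3,4,5-tris(benzyloxy)benzaldehyde | O=Cc1cc(OCc9ccccc9)c(OCc9ccccc9)c(OCc9ccccc9)c1 | starting material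
18 | 1,2,3-tris(benzyloxy)-5-ethynylbenzene | C#Cc1cc(OCc9ccccc9)c(OCc9ccccc9)c(OCc9ccccc9)c1 | intermediate
19 | (Z)-2-[2-(3,4,5-tris(benzyloxy)phenyl)ethenyl]-4,4,5,5-tetramethyl-1,3,2-dioxaborolane | CC1(C)OB(/C=C\c2cc(OCc9ccccc9)c(OCc9ccccc9)c(OCc9ccccc9)c2)OC1(C)C | intermediate
20 | (E)-o-quinone methide: trimer whose C8 (unit 2) carries the methine of a 3,5-bis(benzyloxy)-6-methylenecyclohexa-2,4-dienone, aryl anti to the carbonyl carbon | O[C@@H]1[C@@H](c3c(OCc9ccccc9)cc(OCc9ccccc9)c4c3O[C@H](c8ccc(OCc9ccccc9)c(OCc9ccccc9)c8)[C@H](OCc9ccccc9)C4)c2c(OCc9ccccc9)cc(OCc9ccccc9)c([C@H]3c4c(OCc9ccccc9)cc(OCc9ccccc9)c(/C=C5/C(=O)C=C(OCc9ccccc9)C=C5OCc9ccccc9)c4O[C@H](c8cc(OCc9ccccc9)c(OCc9ccccc9)c(OCc9ccccc9)c8)[C@@H]3OCc9ccccc9)c2O[C@@H]1c8cc(OCc9ccccc9)c(OCc9ccccc9)c(OCc9ccccc9)c8 | intermediate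
21 | boryl tetramer: unit 1 is a 2,3-cis-3,4-trans 5,7,3′,4′,5′-penta-O-benzylflavan with the pinacol boronate at C3 (in place of the 3-oxygen) and C4 bonded to C8 of unit 2; 3-OH of unit 3 free | O[C@@H]1[C@@H](c3c(OCc9ccccc9)cc(OCc9ccccc9)c4c3O[C@H](c8ccc(OCc9ccccc9)c(OCc9ccccc9)c8)[C@H](OCc9ccccc9)C4)c2c(OCc9ccccc9)cc(OCc9ccccc9)c([C@H]3c4c(OCc9ccccc9)cc(OCc9ccccc9)c([C@H]5c6c(OCc9ccccc9)cc(OCc9ccccc9)cc6O[C@H](c8cc(OCc9ccccc9)c(OCc9ccccc9)c(OCc9ccccc9)c8)[C@@H]5B7OC(C)(C)C(C)(C)O7)c4O[C@H](c8cc(OCc9ccccc9)c(OCc9ccccc9)c(OCc9ccccc9)c8)[C@@H]3OCc9ccccc9)c2O[C@@H]1c8cc(OCc9ccccc9)c(OCc9ccccc9)c(OCc9ccccc9)c8 | intermediate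
22 | 3,4,5-tris(benzyloxy)benzoic acid | OC(=O)c1cc(OCc9ccccc9)c(OCc9ccccc9)c(OCc9ccccc9)c1 | starting material
23 | boryl tetramer gallate: 21 with the 3,4,5-tris(benzyloxy)benzoate at O3 of unit 3 | O=C(O[C@@H]1[C@@H](c3c(OCc9ccccc9)cc(OCc9ccccc9)c4c3O[C@H](c8ccc(OCc9ccccc9)c(OCc9ccccc9)c8)[C@H](OCc9ccccc9)C4)c2c(OCc9ccccc9)cc(OCc9ccccc9)c([C@H]3c4c(OCc9ccccc9)cc(OCc9ccccc9)c([C@H]5c6c(OCc9ccccc9)cc(OCc9ccccc9)cc6O[C@H](c8cc(OCc9ccccc9)c(OCc9ccccc9)c(OCc9ccccc9)c8)[C@@H]5B7OC(C)(C)C(C)(C)O7)c4O[C@H](c8cc(OCc9ccccc9)c(OCc9ccccc9)c(OCc9ccccc9)c8)[C@@H]3OCc9ccccc9)c2O[C@@H]1c8cc(OCc9ccccc9)c(OCc9ccccc9)c(OCc9ccccc9)c8)c8cc(OCc9ccccc9)c(OCc9ccccc9)c(OCc9ccccc9)c8 | intermediate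
24 | tetracosa-O-benzyl tetramer gallate: benzyl-protected target with the 3-OH of unit 1 free | O=C(O[C@@H]1[C@@H](c3c(OCc9ccccc9)cc(OCc9ccccc9)c4c3O[C@H](c8ccc(OCc9ccccc9)c(OCc9ccccc9)c8)[C@H](OCc9ccccc9)C4)c2c(OCc9ccccc9)cc(OCc9ccccc9)c([C@H]3c4c(OCc9ccccc9)cc(OCc9ccccc9)c([C@H]5c6c(OCc9ccccc9)cc(OCc9ccccc9)cc6O[C@H](c8cc(OCc9ccccc9)c(OCc9ccccc9)c(OCc9ccccc9)c8)[C@@H]5O)c4O[C@H](c8cc(OCc9ccccc9)c(OCc9ccccc9)c(OCc9ccccc9)c8)[C@@H]3OCc9ccccc9)c2O[C@@H]1c8cc(OCc9ccccc9)c(OCc9ccccc9)c(OCc9ccccc9)c8)c8cc(OCc9ccccc9)c(OCc9ccccc9)c(OCc9ccccc9)c8 | intermediate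
25 | target, all units (2R,3R), all linkages 3,4-trans | O=C(O[C@@H]1[C@@H](c2c(O)cc(O)c3c2O[C@H](c2ccc(O)c(O)c2)[C@H](O)C3)c2c(O)cc(O)c([C@H]3c4c(O)cc(O)c([C@H]5c6c(O)cc(O)cc6O[C@H](c6cc(O)c(O)c(O)c6)[C@@H]5O)c4O[C@H](c4cc(O)c(O)c(O)c4)[C@@H]3O)c2O[C@@H]1c1cc(O)c(O)c(O)c1)c1cc(O)c(O)c(O)c1 | target

**Count**
Total steps: 16. Longest linear sequence: 10 steps (steps 2, 3, 5, 6, 7, 10, 13, 14, 15, 16, from 4).

**Steps most likely to fail**

Step 13 (key step). The crowded, strongly stabilised methide may not be attacked by the weakly nucleophilic alkenylboronate. The facial or exo/endo selectivity may be poor. The C2 cation may lose boron (alkenylation in place of ring closure), or the methide may be trapped by another molecule of substrate. Fallback by the known interflavan coupling: setting out from 10, bromine–lithium exchange and protonation (t-BuLi, THF, −78 °C; MeOH) should give the debrominated trimer F1. TMSOTf-promoted condensation of F1 with the bromine-capped electrophile 9 (CH2Cl2, −78 °C) should give the 8-bromo tetramer F2, with the 4β bond set anti to the 3-benzyloxy group. Esterification with 22 (DCC, DMAP) should give the 8-bromo tetramer gallate F3. Hydrogenolysis (H2, Pd(OH)2 on carbon, Et3N) should remove the benzyl groups and the bromine, and the route is rejoined at 25.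

Step 10. Addition of the bulky aryllithium to the doubly ortho-substituted, electron-rich aldehyde may be slow, so that proton transfer from a benzylic OCH2 group or from the medium quenches the carbanion. Fallback with the roles changed: setting out from 10, bromine–lithium exchange and trapping with the small, reactive electrophile DMF should give the 8-formyl trimer F4. Ortho-specific hydroxyalkylation of bromomagnesium 3,5-bis(benzyloxy)phenoxide (from commercial 3,5-bis(benzyloxy)phenol and EtMgBr, toluene/CH2Cl2, rt) with F4, through a magnesium-chelated transition state, should give the 2-hydroxybenzhydrol, and the route is rejoined at 16.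

Step 12. Re-addition and elimination of rhodium hydride may erode the Z geometry of the alkenylboronate, which would carry the wrong C2/C3 relationship into step 13. Fallback by cis-reduction of an alkynylboronate: setting out from 18, deprotonation (n-BuLi, THF, −78 °C), borylation with 2-isopropoxy-4,4,5,5-tetramethyl-1,3,2-dioxaborolane and acidification (HCl in Et2O) should give the alkynylboronate F5. Hydrozirconation with Cp2Zr(H)Cl (THF, rt) and hydrolysis of the geminal boryl zirconocene with water should give the (Z)-alkenylboronate with the geometry fixed by syn addition, and the route is rejoined at 19.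

**Further compounds**
F1 | step 13 | debrominated trimer: hexa-O-benzylepigallocatechin-(4β→8)-penta-O-benzylepigallocatechin (3-OH free)-(4β→8)-penta-O-benzylepicatechin | O[C@@H]1[C@@H](c3c(OCc9ccccc9)cc(OCc9ccccc9)c4c3O[C@H](c8ccc(OCc9ccccc9)c(OCc9ccccc9)c8)[C@H](OCc9ccccc9)C4)c2c(OCc9ccccc9)cc(OCc9ccccc9)c([C@H]3c4c(OCc9ccccc9)cc(OCc9ccccc9)cc4O[C@H](c8cc(OCc9ccccc9)c(OCc9ccccc9)c(OCc9ccccc9)c8)[C@@H]3OCc9ccccc9)c2O[C@@H]1c8cc(OCc9ccccc9)c(OCc9ccccc9)c(OCc9ccccc9)c8
F2 | step 13 | 8-bromo tetramer | O[C@@H]1[C@@H](c3c(OCc9ccccc9)cc(OCc9ccccc9)c4c3O[C@H](c8ccc(OCc9ccccc9)c(OCc9ccccc9)c8)[C@H](OCc9ccccc9)C4)c2c(OCc9ccccc9)cc(OCc9ccccc9)c([C@H]3c4c(OCc9ccccc9)cc(OCc9ccccc9)c([C@H]5c6c(OCc9ccccc9)cc(OCc9ccccc9)c(Br)c6O[C@H](c8cc(OCc9ccccc9)c(OCc9ccccc9)c(OCc9ccccc9)c8)[C@@H]5OCc9ccccc9)c4O[C@H](c8cc(OCc9ccccc9)c(OCc9ccccc9)c(OCc9ccccc9)c8)[C@@H]3OCc9ccccc9)c2O[C@@H]1c8cc(OCc9ccccc9)c(OCc9ccccc9)c(OCc9ccccc9)c8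
F3 | step 13 | 8-bromo tetramer gallate: F2 with the 3,4,5-tris(benzyloxy)benzoate at O3 of unit 3 | O=C(O[C@@H]1[C@@H](c3c(OCc9ccccc9)cc(OCc9ccccc9)c4c3O[C@H](c8ccc(OCc9ccccc9)c(OCc9ccccc9)c8)[C@H](OCc9ccccc9)C4)c2c(OCc9ccccc9)cc(OCc9ccccc9)c([C@H]3c4c(OCc9ccccc9)cc(OCc9ccccc9)c([C@H]5c6c(OCc9ccccc9)cc(OCc9ccccc9)c(Br)c6O[C@H](c8cc(OCc9ccccc9)c(OCc9ccccc9)c(OCc9ccccc9)c8)[C@@H]5OCc9ccccc9)c4O[C@H](c8cc(OCc9ccccc9)c(OCc9ccccc9)c(OCc9ccccc9)c8)[C@@H]3OCc9ccccc9)c2O[C@@H]1c8cc(OCc9ccccc9)c(OCc9ccccc9)c(OCc9ccccc9)c8)c8cc(OCc9ccccc9)c(OCc9ccccc9)c(OCc9ccccc9)c8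
F4 | step 10 | 8-formyl trimer: 10 with CHO in place of bromine at C8 of unit 2 | O[C@@H]1[C@@H](c3c(OCc9ccccc9)cc(OCc9ccccc9)c4c3O[C@H](c8ccc(OCc9ccccc9)c(OCc9ccccc9)c8)[C@H](OCc9ccccc9)C4)c2c(OCc9ccccc9)cc(OCc9ccccc9)c([C@H]3c4c(OCc9ccccc9)cc(OCc9ccccc9)c(C=O)c4O[C@H](c8cc(OCc9ccccc9)c(OCc9ccccc9)c(OCc9ccccc9)c8)[C@@H]3OCc9ccccc9)c2O[C@@H]1c8cc(OCc9ccccc9)c(OCc9ccccc9)c(OCc9ccccc9)c8
F5 | step 12 | 2-{[3,4,5-tris(benzyloxy)phenyl]ethynyl}-4,4,5,5-tetramethyl-1,3,2-dioxaborolane | CC1(C)OB(C#Cc2cc(OCc9ccccc9)c(OCc9ccccc9)c(OCc9ccccc9)c2)OC1(C)C
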